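## Retrosynthetic overview
1. Both O-heterocycles are opened at once. The pyran goes back to an aryl 1,1-dimethylpropargyl ether (retro oxa-6π / 1,5-H shift / Claisen). The dihydrofuran C2–O bond goes back to an (S)-epoxide, that is, to a plain 3'-prenyl group next to a free 4'-OH.
2. This leaves an unprotected, open 3'-prenyl-4-(propargyloxy)chalcone, which is cut at the enone by a Claisen–Schmidt disconnection.
3. The ketone half comes from 2,4-dihydroxyacetophenone and prenyl bromide (C-prenylation). The aldehyde half comes from 4-hydroxybenzaldehyde and 3-chloro-3-methylbut-1-yne (O-alkylation).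
4. Ring order: both benzene rings are bought. In the last flask the dihydrofuran closes first (0 °C to rt, fixing the (R) centre by inversion of the (S)-epoxide) and the pyran second (180 °C), with nothing isolated in between.

Assumption: the catalyst of step 4 is the ent-Shi ketone, 1,2:4,5-di-O-isopropylidene-β-L-erythro-2,3-hexodiulo-2,6-pyranose, C12H18O6, SMILES C1[C@@H]([C@@H](C(=O)[C@@](O1)(CO2)OC2(C)C)O3)OC3(C)C. It is bought (or made beforehand from L-fructose) and, as a catalyst, is neither numbered nor counted as a step.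

## Route

Step 1
Reactants: 1 2,4-dihydroxyacetophenone; 2 prenyl bromide (1-bromo-3-methylbut-2-ene)
Product: 3 1-[2,4-dihydroxy-3-(3-methylbut-2-en-1-yl)phenyl]ethan-1-one
Conditions: KOH (1.0 equiv), H2O, 0 °C to rt, 16 h; chromatography (removes 5-prenyl and O-prenyl isomers)
Reagents that add atoms: none
Why: Nuclear C-prenylation of an ambident phenoxide, in which water hydrogen-bonds the phenoxide oxygens so that the soft allylic bromide is taken by C3, the doubly activated carbon between the two oxygens, as in the classical isocordoin-type preparations; no stereocentre is formed.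

Step 2
Reactants: 4 4-hydroxybenzaldehyde; 5 3-chloro-3-methylbut-1-yne
Product: 6 4-[(2-methylbut-3-yn-2-yl)oxy]benzaldehyde
Conditions: K2CO3 (1.5 equiv), KI (10 mol %), CuI (5 mol %), DMF, 60 °C, 12 h
Reagents that add atoms: none
Why: Copper-assisted Williamson-type O-propargylation, in which the tertiary propargylic chloride ionises through its copper acetylide and the phenoxide captures the cation at the tertiary carbon; the aldehyde is untouched and no stereocentre is formed.

Step 3
Reactants: 3 1-[2,4-dihydroxy-3-(3-methylbut-2-en-1-yl)phenyl]ethan-1-one; 6 4-[(2-methylbut-3-yn-2-yl)oxy]benzaldehyde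
Product: 8 (E)-1-[2,4-dihydroxy-3-(3-methylbut-2-en-1-yl)phenyl]-3-{4-[(2-methylbut-3-yn-2-yl)oxy]phenyl}prop-2-en-1-one, via aldol adduct 7 (not isolated)
Conditions: KOH (50% aq, 12 equiv), EtOH, rt, 48 h; then 2 M HCl to pH 4, 0 °C
Reagents that add atoms: none
Why: Claisen–Schmidt aldol condensation of the methyl ketone with a non-enolisable aldehyde, in which E1cB loss of water from 7 gives the conjugated (E)-enone under thermodynamic control, while the prenyl group and the quaternary propargyl ether (no propargylic H to isomerise) are inert to aqueous KOH.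

Step 4
Reactants: 8 (E)-1-[2,4-dihydroxy-3-(3-methylbut-2-en-1-yl)phenyl]-3-{4-[(2-methylbut-3-yn-2-yl)oxy]phenyl}prop-2-en-1-one
Product: 13 (E)-3-(2,2-dimethyl-2H-chromen-6-yl)-1-[(2R)-4-hydroxy-2-(2-hydroxypropan-2-yl)-2,3-dihydro-1-benzofuran-5-yl]prop-2-en-1-one (target), via epoxide 9 (not isolated), via dihydrobenzofuran propargyl ether 10 (not isolated), via allenylphenol 11 (not isolated), via quinone methide 12 (not isolated)
Conditions: 1,2:4,5-di-O-isopropylidene-β-L-erythro-2,3-hexodiulo-2,6-pyranose (ent-Shi ketone, C12H18O6, 30 mol %), Oxone (2KHSO5·KHSO4·K2SO4, 1.0 equiv) and K2CO3 (4.2 equiv) added in parallel over 2 h, Bu4NHSO4 (4 mol %), MeCN–CH2(OMe)2 / aq Na2B4O7–Na2H2EDTA buffer (pH 10.5), 0 °C, then rt, 1 h; extract into o-dichlorobenzene, wash with NaH2PO4/Na2HPO4 buffer (pH 7), distil off low boilers; 180 °C, 3 h, N2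
Reagents that add atoms: Oxone, active component potassium peroxymonosulfate KHSO5, [K+].[O-]S(=O)(=O)OO
Why: Proposed new method: the chiral dioxirane formed from the ketone and KHSO5 (Shi asymmetric epoxidation) oxidises only the electron-rich trisubstituted prenyl C=C (enone and terminal alkyne are too electron-poor) on the face that gives (S)-epoxide 9, the 4'-phenoxide present at pH 10.5 opens 9 at once by 5-exo-tet SN2 attack at the secondary carbon with clean inversion and so sets the (R) centre of 10 (the 2'-OH stays chelated to the ketone), and heating the unpurified o-dichlorobenzene extract then triggers the aryl propargyl ether Claisen rearrangement, 1,5-H shift and oxa-6π electrocyclisation (11, 12) that closes the pyran without touching the stereocentre, the closest known reaction types being the Shi epoxidation–cyclisation of masked o-prenylphenols and the thermal conversion of aryl 1,1-dimethylpropargyl ethers into 2,2-dimethyl-2H-chromenes, here run back to back on a fully unprotected chalcone.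

## Compound list
1 | 2,4-dihydroxyacetophenone | CC(=O)c1ccc(O)cc1O | starting material
2 | prenyl bromide (1-bromo-3-methylbut-2-ene) | CC(C)=CCBr | starting material
3 | 1-[2,4-dihydroxy-3-(3-methylbut-2-en-1-yl)phenyl]ethan-1-one | CC(=O)c1ccc(O)c(CC=C(C)C)c1O | intermediate
4 | 4-hydroxybenzaldehyde | O=Cc1ccc(O)cc1 | starting material
5 | 3-chloro-3-methylbut-1-yne | C#CC(C)(C)Cl | starting material
6 | 4-[(2-methylbut-3-yn-2-yl)oxy]benzaldehyde | C#CC(C)(C)Oc1ccc(C=O)cc1 | intermediate
7 | aldol adduct, 1-[2,4-dihydroxy-3-(3-methylbut-2-en-1-yl)phenyl]-3-hydroxy-3-{4-[(2-methylbut-3-yn-2-yl)oxy]phenyl}propan-1-one (racemic) | CC(C)=CCc1c(O)ccc(C(=O)CC(O)c2ccc(OC(C)(C)C#C)cc2)c1O | intermediate (not isolated)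
8 | (E)-1-[2,4-dihydroxy-3-(3-methylbut-2-en-1-yl)phenyl]-3-{4-[(2-methylbut-3-yn-2-yl)oxy]phenyl}prop-2-en-1-one | CC(C)=CCc1c(O)ccc(C(=O)/C=C/c2ccc(OC(C)(C)C#C)cc2)c1O | intermediate
9 | (E)-1-(3-{[(2S)-3,3-dimethyloxiran-2-yl]methyl}-2,4-dihydroxyphenyl)-3-{4-[(2-methylbut-3-yn-2-yl)oxy]phenyl}prop-2-en-1-one | CC1(C)O[C@H]1Cc2c(O)ccc(C(=O)/C=C/c3ccc(OC(C)(C)C#C)cc3)c2O | intermediate (not isolated)
10 | (E)-1-[(2R)-4-hydroxy-2-(2-hydroxypropan-2-yl)-2,3-dihydro-1-benzofuran-5-yl]-3-{4-[(2-methylbut-3-yn-2-yl)oxy]phenyl}prop-2-en-1-one | C#CC(C)(C)Oc1ccc(/C=C/C(=O)c2ccc3c(c2O)C[C@H](C(C)(C)O)O3)cc1 | intermediate (not isolated)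
11 | (E)-1-[(2R)-4-hydroxy-2-(2-hydroxypropan-2-yl)-2,3-dihydro-1-benzofuran-5-yl]-3-[4-hydroxy-3-(3-methylbuta-1,2-dien-1-yl)phenyl]prop-2-en-1-one | CC(C)=C=Cc1cc(/C=C/C(=O)c2ccc3c(c2O)C[C@H](C(C)(C)O)O3)ccc1O | intermediate (not isolated)
12 | o-quinone methide, 4-{(E)-3-[(2R)-4-hydroxy-2-(2-hydroxypropan-2-yl)-2,3-dihydro-1-benzofuran-5-yl]-3-oxoprop-1-en-1-yl}-6-(3-methylbut-2-en-1-ylidene)cyclohexa-2,4-dien-1-one (exocyclic C=C geometry not fixed) | CC(C)=CC=C1C=C(/C=C/C(=O)c2ccc3c(c2O)C[C@H](C(C)(C)O)O3)C=CC1=O | intermediate (not isolated)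
13 | (E)-3-(2,2-dimethyl-2H-chromen-6-yl)-1-[(2R)-4-hydroxy-2-(2-hydroxypropan-2-yl)-2,3-dihydro-1-benzofuran-5-yl]prop-2-en-1-one | CC1(C)C=Cc2cc(/C=C/C(=O)c3ccc4c(c3O)C[C@H](C(C)(C)O)O4)ccc2O1 | target

## Step count, risks and fallbacks
Total steps: 4. Longest linear sequence: 3 (steps 1, 3 and 4; step 2 runs in parallel).

**Step 4 (highest risk).**
- The free 4'-phenoxide and the 2'-hydroxychalcone may be attacked by KHSO5 in Dakin-type or Algar–Flynn–Oyamada-type side reactions.
- Salts carried into the hot stage may isomerise the chalcone to the flavanone.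

The fallback sets out from 8. The more acidic, non-chelated 4'-OH is capped with Boc2O (1.05 equiv, 4-(dimethylamino)pyridine cat., CH2Cl2, 0 °C) to give the 4'-O-Boc chalcone F5. Epoxidation with the same ketone and KHSO5 then gives the isolable, chromatographable 4'-O-Boc (S)-epoxide F6. Pure F6 is heated alone in o-dichlorobenzene at 180 °C. Thermolysis of the aryl tert-butyl carbonate unmasks the phenol, so the route is rejoined at 9 in the hot flask. Compound 9 closes to 10 while the propargyl ether rearranges, so both rings again arise in that single heating to 13. Premature loss of Boc during the epoxidation is harmless, because it leads to 10.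

**Step 1.** The phenoxide is ambident, so 4-O-prenyl, 5-prenyl and bis-prenyl products compete, and about 30–40% of 3 is realistic.

The fallback sets out from 1 and moves the C–C bond formation to a sigmatropic step. O-alkylation of the 4-OH of 1 with 5 (K2CO3, KI, CuI, DMF, 60 °C) gives the propargyl ether 1-[2-hydroxy-4-(2-methylbut-3-yn-2-yloxy)phenyl]ethanone F1. Semihydrogenation (H2, Pd/CaCO3 poisoned with Pb(OAc)2, quinoline, EtOAc, rt) gives the 1,1-dimethylallyl ether 1-[2-hydroxy-4-(2-methylbut-3-en-2-yloxy)phenyl]ethanone F2. An aromatic Claisen rearrangement (N,N-diethylaniline, 130 °C) then delivers the allyl unit with inversion, as a prenyl group, to C3. That position is favoured by bond fixation from the chelated 2-OH. The route is rejoined at 3.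

**Step 3.**
- The doubly deprotonated ketone enolises reluctantly, so conversion can stall.
- Acidification can give some flavanone.

The fallback sets out from 3. Selective protection of the 4-OH (MOMCl, K2CO3, acetone, rt) gives the mono-MOM ketone 1-[2-hydroxy-4-(methoxymethoxy)-3-(3-methylbut-2-en-1-yl)phenyl]ethanone F3. This behaves as an ordinary 2'-hydroxyacetophenone and condenses with 6 (KOH, EtOH, rt) to the 4'-O-MOM chalcone F4. Brief treatment with 3 M HCl in MeOH at 50 °C removes the acetal, and the route is rejoined at 8.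

## Further compounds
F1 | step 1 | 1-[2-hydroxy-4-(2-methylbut-3-yn-2-yloxy)phenyl]ethanone | CC(=O)c1ccc(OC(C)(C)C#C)cc1O
F2 | step 1 | 1-[2-hydroxy-4-(2-methylbut-3-en-2-yloxy)phenyl]ethanone | CC(=O)c1ccc(OC(C)(C)C=C)cc1O
F3 | step 3 | 1-[2-hydroxy-4-(methoxymethoxy)-3-(3-methylbut-2-en-1-yl)phenyl]ethanone | CC(=O)c1ccc(OCOC)c(CC=C(C)C)c1O
F4 | step 3 | 4'-O-MOM chalcone, (E)-1-[2-hydroxy-4-(methoxymethoxy)-3-(3-methylbut-2-en-1-yl)phenyl]-3-{4-[(2-methylbut-3-yn-2-yl)oxy]phenyl}prop-2-en-1-one | CC(C)=CCc1c(OCOC)ccc(C(=O)/C=C/c2ccc(OC(C)(C)C#C)cc2)c1O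
F5 | step 4 | 4'-O-Boc chalcone, tert-butyl 3-hydroxy-2-(3-methylbut-2-en-1-yl)-4-[(E)-3-{4-[(2-methylbut-3-yn-2-yl)oxy]phenyl}prop-2-enoyl]phenyl carbonate | CC(C)=CCc1c(OC(=O)OC(C)(C)C)ccc(C(=O)/C=C/c2ccc(OC(C)(C)C#C)cc2)c1O
F6 | step 4 | 4'-O-Boc (S)-epoxide, tert-butyl 2-{[(2S)-3,3-dimethyloxiran-2-yl]methyl}-3-hydroxy-4-[(E)-3-{4-[(2-methylbut-3-yn-2-yl)oxy]phenyl}prop-2-enoyl]phenyl carbonate | CC1(C)O[C@H]1Cc2c(OC(=O)OC(C)(C)C)ccc(C(=O)/C=C/c3ccc(OC(C)(C)C#C)cc3)c2O
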